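## Retrosynthetic overview
1. The target comes from its hexa-O-benzyl ether by hydrogenolysis. The C4(ring C)–C6(ring D) bond is cut the way the plant is thought to make it: a 3-deoxyflavan-4-yl cation plus a teracacidin-type nucleophile, attacked anti to the 2-aryl group (2,4-trans).
2. Both pyran rings are traced back to one achiral 2'-hydroxychalcone.
3. Ring C: a reversible chalcone-isomerase-type oxa-Michael closure is drained in the same flask by reductase-type asymmetric transfer hydrogenation (dynamic kinetic resolution). This gives the (2S,4S)-flavan-4-ol.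
4. Ring F: an Algar–Flynn–Oyamada oxidative closure (3-hydroxylase/flavonol-synthase counterpart) gives the planar flavonol. One syn,syn asymmetric hydrogenation then sets C2, C3 and C4 all-cis.
5. The chalcone comes from a Claisen–Schmidt condensation of 3,4-di-O-benzylgallacetophenone with 4-(benzyloxy)benzaldehyde. Rings C and F are closed in parallel branches and then joined; benzene rings A, B, D and E are bought.

Assumption: the target is taken exactly as drawn, that is (2S,4S)-7,8,4'-trihydroxyflavan-(4β→6)-(2R,3R,4R)-teracacidin, and the (R,R)-NHC ligand of step 5 is assumed to give the (2R,3R,4R)-diol; if the sense of induction is opposite, the equally available (S,S)-ligand is used and nothing else changes.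

## Route

Step 1
Reactants: 1 2',3',4'-trihydroxyacetophenone (gallacetophenone)
Product: 2 1-[3,4-bis(benzyloxy)-2-hydroxyphenyl]ethan-1-one
Conditions: BnBr (2.1 equiv), K2CO3 (2.2 equiv), acetone, reflux, 12 h
Reagents that add atoms: benzyl bromide, BrCc1ccccc1
Why: Williamson ether synthesis in which the 2-OH, tied up in a strong hydrogen bond to the acetyl carbonyl, is the least acidic and least nucleophilic of the three phenols and stays free for the later ring closures; no stereocentre is formed.

Step 2
Reactants: 2 1-[3,4-bis(benzyloxy)-2-hydroxyphenyl]ethan-1-one; 3 4-(benzyloxy)benzaldehyde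
Product: 4 (E)-1-[3,4-bis(benzyloxy)-2-hydroxyphenyl]-3-[4-(benzyloxy)phenyl]prop-2-en-1-one
Conditions: KOH (50% aq, 5 equiv), EtOH–THF, rt, 36 h; then 1 M HCl
Reagents that add atoms: none
Why: Claisen–Schmidt (crossed aldol) condensation of the methyl ketone enolate on a non-enolisable aldehyde followed by E1cB loss of water, which gives the conjugated (E)-enone as the thermodynamic product; no stereocentre is formed.

Step 3
Reactants: 4 (E)-1-[3,4-bis(benzyloxy)-2-hydroxyphenyl]-3-[4-(benzyloxy)phenyl]prop-2-en-1-one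
Product: 6 (2S,4S)-7,8-bis(benzyloxy)-2-[4-(benzyloxy)phenyl]chroman-4-ol, via racemic flavanone 5 (not isolated)
Conditions: DBU (3.3 equiv), MeCN, 40 °C, 3 h; then HCO2H (3.0 equiv), RuCl[(S,S)-TsDPEN](p-cymene) (1 mol %), 40 °C, 24 h; crystallised
Reagents that add atoms: none
Why: Proposed new method: DBU makes the chalcone-isomerase-type 6-endo-trig oxa-Michael closure of ring C reversible, so 4 and both enantiomers of 5 interconvert, while the (S,S)-configured Noyori–Ikariya ruthenium hydride reduces only (2S)-5 fast because its preferred carbonyl face (giving 4S) is there also the face anti to the 2-aryl group, which drains the whole pool into the 2,4-cis (2S,4S)-alcohol and so sets C2 by dynamic kinetic resolution; the closest known reaction type is asymmetric transfer hydrogenation of 2-substituted chroman-4-ones under racemisation by retro-oxa-Michael elimination, extended here to start from the open chalcone.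

Step 4
Reactants: 4 (E)-1-[3,4-bis(benzyloxy)-2-hydroxyphenyl]-3-[4-(benzyloxy)phenyl]prop-2-en-1-one
Product: 8 7,8-bis(benzyloxy)-2-[4-(benzyloxy)phenyl]-3-hydroxy-4H-chromen-4-one, via racemic trans-dihydroflavonol 7 (not isolated)
Conditions: 30% aq H2O2 (5 equiv), 2 M NaOH (4 equiv), MeOH–THF, 0 °C to rt, 6 h; then 1 M HCl
Reagents that add atoms: hydrogen peroxide, OO
Why: Algar–Flynn–Oyamada oxidative cyclisation, the laboratory counterpart of flavanone 3-hydroxylase plus flavonol synthase: hydroperoxide oxygenates Cα while the 2'-phenoxide closes ring F at Cβ to give 7, a chalcone that lacks a 6'-substituent and carries a p-alkoxy ring B closes to the six-membered ring rather than to the aurone, and excess peroxide dehydrogenates 7 to the planar flavonol, so no stereocentre has to be controlled here.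

Step 5
Reactants: 8 7,8-bis(benzyloxy)-2-[4-(benzyloxy)phenyl]-3-hydroxy-4H-chromen-4-one
Product: 10 (2R,3R,4R)-7,8-bis(benzyloxy)-2-[4-(benzyloxy)phenyl]chromane-3,4-diol (tri-O-benzyl-(−)-teracacidin), via cis-dihydroflavonol 9 (not isolated)
Conditions: [Ru(cod)(2-methylallyl)2] (5 mol %), (R,R)-SINpEt·HBF4 (1,3-bis[(1R)-1-(naphthalen-1-yl)ethyl]imidazolinium tetrafluoroborate, 10 mol %), KOtBu (12 mol %), hexane, 70 °C, 16 h (catalyst preformed); then 8, H2 (120 bar), toluene, 40 °C, 48 h; crystallised
Reagents that add atoms: none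
Why: Proposed new method: the chiral Ru–NHC hydride adds H2 syn across C2=C3 of the pyranone from one face to give the kinetic cis-dihydroflavonol 9, whose ketone is then hydrogenated from the same face because the other one now carries the 2-aryl group and the axial 3-OH, so C2, C3 and C4 are set in one operation as the 2,3-cis-3,4-cis array with the absolute sense fixed by the ligand; the closest known reaction types are Ru–NHC-catalysed asymmetric hydrogenation of flavones to cis-flavan-4-ols and the heterogeneous hydrogenation of 7,8-dialkoxyflavonols, which gives the racemic all-cis 3,4-diols.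

Step 6
Reactants: 6 (2S,4S)-7,8-bis(benzyloxy)-2-[4-(benzyloxy)phenyl]chroman-4-ol; 10 (2R,3R,4R)-7,8-bis(benzyloxy)-2-[4-(benzyloxy)phenyl]chromane-3,4-diol
Product: 12 (2R,3R,4R)-7,8-bis(benzyloxy)-6-{(2S,4R)-7,8-bis(benzyloxy)-2-[4-(benzyloxy)phenyl]chroman-4-yl}-2-[4-(benzyloxy)phenyl]chromane-3,4-diol (hexa-O-benzyl ether of the target), via flavan-4-yl cation 11 (not isolated)
Conditions: 10 (3 equiv, excess recovered), TsOH·H2O (5 mol %), CH2Cl2–(CF3)2CHOH 4:1, −20 °C, 6 added over 2 h; Et3N quench
Reagents that add atoms: none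
Why: Biomimetic proanthocyanidin-type dehydrative Friedel–Crafts alkylation in which the 3-deoxy benzylic alcohol 6 ionises far more readily than the 4-OH of 10 (held back by the inductive effect of its neighbouring 3-OH) to the cation 11 stabilised by O1 and the 7-alkoxy group, C6 of 10 (para to O1, ortho to 7-OBn) is its most nucleophilic carbon, and pseudo-axial attack on the half-chair cation with the 2-aryl group equatorial places the new bond anti to that aryl group and sets the 2,4-trans (4β) linkage, while excess 10 and slow addition of 6 suppress self-condensation.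

Step 7
Reactants: 12 hexa-O-benzyl ether of the target
Product: 13 (2R,3R,4R)-6-[(2S,4S)-7,8-dihydroxy-2-(4-hydroxyphenyl)chroman-4-yl]-2-(4-hydroxyphenyl)chromane-3,4,7,8-tetrol (target)
Conditions: H2 (1 atm), 10% Pd/C, EtOAc–MeOH, rt, 3 h; filtered and concentrated under argon
Reagents that add atoms: none
Why: Catalytic hydrogenolysis of the six aryl benzyl ethers under neutral conditions, which is much faster than cleavage of the secondary benzylic C4–OH, of the cyclic benzylic C2–O bonds or of the diarylmethine carbon, so no stereocentre is touched.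

## Compound list
1 | 2',3',4'-trihydroxyacetophenone (gallacetophenone) | CC(=O)c1ccc(O)c(O)c1O | starting material
2 | 1-[3,4-bis(benzyloxy)-2-hydroxyphenyl]ethan-1-one | CC(=O)c1ccc(OCc2ccccc2)c(OCc2ccccc2)c1O | intermediate
3 | 4-(benzyloxy)benzaldehyde | O=Cc1ccc(OCc2ccccc2)cc1 | starting material
4 | (E)-1-[3,4-bis(benzyloxy)-2-hydroxyphenyl]-3-[4-(benzyloxy)phenyl]prop-2-en-1-one (chalcone) | O=C(/C=C/c1ccc(OCc2ccccc2)cc1)c1ccc(OCc2ccccc2)c(OCc2ccccc2)c1O | intermediate
5 | rac-7,8-bis(benzyloxy)-2-[4-(benzyloxy)phenyl]chroman-4-one (racemic, enantiomers interconvert, formed and consumed in the flask of step 3) | O=C1CC(c2ccc(OCc3ccccc3)cc2)Oc2c(OCc3ccccc3)c(OCc3ccccc3)ccc12 | intermediate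
6 | (2S,4S)-7,8-bis(benzyloxy)-2-[4-(benzyloxy)phenyl]chroman-4-ol (2,4-cis) | c5ccccc5COc1ccc([C@@H]2C[C@H](O)c3ccc(OCc5ccccc5)c(OCc5ccccc5)c3O2)cc1 | intermediate
7 | (±)-trans-7,8-bis(benzyloxy)-2-[4-(benzyloxy)phenyl]-3-hydroxychroman-4-one (racemic, 2R,3R enantiomer drawn, formed and consumed in the flask of step 4) | c1cc2c(c(OCc3ccccc3)c1OCc3ccccc3)O[C@H](c1ccc(OCc3ccccc3)cc1)[C@@H](O)C2=O | intermediate
8 | 7,8-bis(benzyloxy)-2-[4-(benzyloxy)phenyl]-3-hydroxy-4H-chromen-4-one (flavonol) | O=c1c(O)c(-c2ccc(OCc3ccccc3)cc2)oc2c(OCc3ccccc3)c(OCc3ccccc3)ccc12 | intermediate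
9 | (2R,3S)-7,8-bis(benzyloxy)-2-[4-(benzyloxy)phenyl]-3-hydroxychroman-4-one (2,3-cis, formed and consumed in the flask of step 5) | c1cc2c(c(OCc3ccccc3)c1OCc3ccccc3)O[C@H](c1ccc(OCc3ccccc3)cc1)[C@H](O)C2=O | intermediate
10 | (2R,3R,4R)-7,8-bis(benzyloxy)-2-[4-(benzyloxy)phenyl]chromane-3,4-diol (2,3-cis-3,4-cis, tri-O-benzyl-(−)-teracacidin) | c1cc2c(c(OCc3ccccc3)c1OCc3ccccc3)O[C@H](c1ccc(OCc3ccccc3)cc1)[C@H](O)[C@@H]2O | intermediate
11 | (2S)-7,8-bis(benzyloxy)-2-[4-(benzyloxy)phenyl]chroman-4-ylium (formed and consumed in the flask of step 6) | c5ccccc5COc1ccc([C@@H]2C[CH+]c3ccc(OCc5ccccc5)c(OCc5ccccc5)c3O2)cc1 | intermediate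
12 | (2R,3R,4R)-7,8-bis(benzyloxy)-6-{(2S,4R)-7,8-bis(benzyloxy)-2-[4-(benzyloxy)phenyl]chroman-4-yl}-2-[4-(benzyloxy)phenyl]chromane-3,4-diol (upper unit 2,4-trans; the label 4R comes only from the changed CIP ranking of the O-benzylated ring D and is the same arrangement as 4S in 13) | c5ccccc5COc1ccc([C@@H]2C[C@@H](c3cc4c(c(OCc5ccccc5)c3OCc5ccccc5)O[C@H](c3ccc(OCc5ccccc5)cc3)[C@H](O)[C@@H]4O)c3ccc(OCc5ccccc5)c(OCc5ccccc5)c3O2)cc1 | intermediate
13 | (2R,3R,4R)-6-[(2S,4S)-7,8-dihydroxy-2-(4-hydroxyphenyl)chroman-4-yl]-2-(4-hydroxyphenyl)chromane-3,4,7,8-tetrol (CNP0209379.1) | Oc1ccc([C@@H]2C[C@@H](c3cc4c(c(O)c3O)O[C@H](c3ccc(O)cc3)[C@H](O)[C@@H]4O)c3ccc(O)c(O)c3O2)cc1 | target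

## Step count and risks
Total step count: 7. Longest linear sequence: 6 (steps 1, 2, 4, 5, 6, 7).

**Step 5 is the most likely to fail.** The flavonol may shut the catalyst down by O,O-chelation. The tetrasubstituted C2=C3 bond may be reduced slowly or with low ee. Compound 9 may also epimerise at C3 before its ketone is reduced.
- The fallback sets out from 6 and comes back at 10. The C2 centre fixed in step 3 then controls the whole triad by substrate control, and no second chiral catalyst is needed.
- Compound 6 is dehydrated (MsCl, Et3N, CH2Cl2, 0 °C) to (2S)-7,8-bis(benzyloxy)-2-[4-(benzyloxy)phenyl]-2H-chromene F2.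
- A Woodward cis-hydroxylation follows (I2, AgOAc, AcOH, rt, then water). Iodine adds on the face anti to the aryl group and acetate opens at the benzylic C4. This gives (2R,3R,4R)-7,8-bis(benzyloxy)-2-[4-(benzyloxy)phenyl]-3-iodochroman-4-yl acetate F3, with the aryl group and acetate on one face and iodine on the other.
- Silver-assisted displacement of iodide by the neighbouring acetate from the aryl-bearing face, then hydrolysis of the acetoxonium ion, gives (2R,3R,4R)-7,8-bis(benzyloxy)-2-[4-(benzyloxy)phenyl]-4-hydroxychroman-3-yl acetate F4.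
- Methanolysis (K2CO3, MeOH) of F4 gives 10.

**Step 3 is second.** The ruthenium hydride may reduce the open chalcone in the conjugate sense to the dihydrochalcone faster than ring C closes. Racemisation of 5 may also be too slow for a dynamic process.
- The fallback sets out from 4 and comes back at 6. It replaces the dynamic resolution with face-selective hydrogenation of a planar heterocycle.
- Compound 4 is cyclodehydrogenated (I2 10 mol %, DMSO, 130 °C, a flavone-synthase-type closure) to 7,8-bis(benzyloxy)-2-[4-(benzyloxy)phenyl]-4H-chromen-4-one F1.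
- F1 is hydrogenated with the Ru–NHC catalyst and ligand enantiomer of step 5, a reaction type that is known for flavones. Syn delivery of hydrogen gives the 2,4-cis alcohol 6 directly.

**Step 6 is third.** Ring A of 6 is as nucleophilic as ring D of 10, so self-condensation can compete. The diol oxygens of 10 can be alkylated. The 4-OH of 10 can ionise and epimerise to the 3,4-trans diol.
- The fallback sets out from 10 and comes back at 13. It changes the nucleophile from an aryl ether to a free phenol.
- Compound 10 is debenzylated first (H2, Pd/C, EtOAc–MeOH) to (2R,3R,4R)-2-(4-hydroxyphenyl)chromane-3,4,7,8-tetrol, (−)-teracacidin F5. Its phenolic ring D is far more nucleophilic than the benzylated ring A of 6.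
- F5 (2 equiv) is coupled with 6 (TsOH·H2O 2 mol %, THF–(CF3)2CHOH, −20 °C). The product is (2R,3R,4R)-6-{(2S,4S)-7,8-bis(benzyloxy)-2-[4-(benzyloxy)phenyl]chroman-4-yl}-2-(4-hydroxyphenyl)chromane-3,4,7,8-tetrol F6.
- Hydrogenolysis of F6 under the conditions of step 7 gives 13.

## Further compounds
F1 | step 3 | 7,8-bis(benzyloxy)-2-[4-(benzyloxy)phenyl]-4H-chromen-4-one | O=c1cc(-c2ccc(OCc3ccccc3)cc2)oc2c(OCc3ccccc3)c(OCc3ccccc3)ccc12
F2 | step 5 | (2S)-7,8-bis(benzyloxy)-2-[4-(benzyloxy)phenyl]-2H-chromene | c5ccccc5COc1ccc([C@@H]2C=Cc3ccc(OCc5ccccc5)c(OCc5ccccc5)c3O2)cc1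
F3 | step 5 | (2R,3R,4R)-7,8-bis(benzyloxy)-2-[4-(benzyloxy)phenyl]-3-iodochroman-4-yl acetate (2,3-trans-3,4-trans) | c5ccccc5COc1ccc([C@@H]2[C@@H](I)[C@H](OC(C)=O)c3ccc(OCc5ccccc5)c(OCc5ccccc5)c3O2)cc1
F4 | step 5 | (2R,3R,4R)-7,8-bis(benzyloxy)-2-[4-(benzyloxy)phenyl]-4-hydroxychroman-3-yl acetate (all-cis) | c1cc2c(c(OCc3ccccc3)c1OCc3ccccc3)O[C@H](c1ccc(OCc3ccccc3)cc1)[C@H](OC(C)=O)[C@@H]2O
F5 | step 6 | (2R,3R,4R)-2-(4-hydroxyphenyl)chromane-3,4,7,8-tetrol, (−)-teracacidin | c1cc2c(c(O)c1O)O[C@H](c1ccc(O)cc1)[C@H](O)[C@@H]2O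
F6 | step 6 | (2R,3R,4R)-6-{(2S,4S)-7,8-bis(benzyloxy)-2-[4-(benzyloxy)phenyl]chroman-4-yl}-2-(4-hydroxyphenyl)chromane-3,4,7,8-tetrol | c5ccccc5COc1ccc([C@@H]2C[C@@H](c3cc4c(c(O)c3O)O[C@H](c3ccc(O)cc3)[C@H](O)[C@@H]4O)c3ccc(OCc5ccccc5)c(OCc5ccccc5)c3O2)cc1
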